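## Structural features

Compound 31 is a cembranoid: a 14-membered carbocycle (C1–C14) whose C1 and C3 are bridged by O–C16(=O)–C15(CH3), so that a δ-lactone shares C1–C2–C3 with the large ring. Its seven stereocentres form three separate groups: C15/C1/C3/C4 on and beside the lactone (C15–C1 and C3–C4 adjacent, C1/C3 in a 1,3-relation), the adjacent pair C11/C12 of the trans trisubstituted epoxide, and the isolated quaternary C8 carrying the hydroperoxide next to the E-C6=C7 alkene. On the lactone the C17 methyl is trans to the C1 chain and the C1 and C3 substituents are cis, so all three can be equatorial; C15, the only epimerisable centre, therefore has the configuration expected to be the more stable one. The tertiary allylic hydroperoxide is the most fragile group (reduction, Hock cleavage, allylic peroxide shift, base, metals). The 11,12-epoxide is acid-labile, and the lactone is both an electrophile and a carbon acid. The real difficulty is to close the 14-membered ring while the three remote stereochemical groups are each set by their own control element, and to bring in the hydroperoxide last. Ring closure uses the segment C4(OH)(CH3)–C5H2–C6: this is what remains of a 2,2-disubstituted 4,5-oxirane opened at its CH2 end, and C6, allylic to C7=C8 in the deoxy compound, can hold a sulfonyl-stabilised carbanion. The same C7=C8 alkene later becomes C6=C7 with oxygen on C8 in the ene reaction.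

## Logic of the disconnections

31 ⇒ 30. The C8–O bond is cut, the double bond returns from C6=C7 to C7=C8 and a hydrogen returns to C6 (ene retron). The hydroperoxide would survive none of the carbanion, reducing or Lewis-acidic steps, so it is introduced last. C8 stops being a stereocentre in 30. The forward step must take the hydrogen from C6 rather than from C19 and must attack one face of the ring alkene.

30 ⇒ 29. A C6–H bond is exchanged for C6–S. The sulfonyl group is the handle that makes C6 a carbanion. The forward reduction must remove it without moving C7=C8 and without touching lactone or epoxide.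

29 ⇒ 27. The C5–C6 bond is cut, which opens the carbocycle and turns the C4 carbinol into the 4,5-oxirane. This leaves a monocyclic lactone whose C4 configuration is stored in the epoxide. A descriptor-by-descriptor comparison of 27, 29 and 31 shows the same configuration at C1, C3, C4, C11, C12 and C15 throughout. One point of the usual description of this closure needs correcting: because the carbanion attacks the oxirane carbon remote from the tether, it is the endo mode of epoxide opening, not exo. The forward step must choose C5 over the second epoxide and over the lactone carbonyl.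

27 ⇒ 26. The two C–O bonds of the 11,12-epoxide are cut. This acid-labile group is placed after every acidic step and directly before the carbanion step. The chain of 26 then carries no stereocentre. The forward epoxidation must be reagent-controlled and must leave C7=C8 alone.

26 ⇒ 19 + 24. The C10–C11 bond between an sp2 and an sp3 carbon is cut. This is convergent: the sulfone arrives complete in 24, both alkene geometries are fixed in the fragments, and no acidic sulfone is present while C15 of 19 is equilibrated. The organometallic derived from 24 must tolerate lactone, oxirane and its own sulfone.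

24 ⇒ 23 ⇒ 22 ⇒ 20. The C6–S bond, then both C–Br bonds, then C6–C7 and C8–C19 are cut (carbometalation retron). This reaches a four-carbon alkynol; the forward carbometalation must be syn and regioselective so that C7=C8 is E.

19 ⇒ 17. The C5–O bond of the oxirane is cut to a tertiary alcohol and a primary sulfonate, and C15 is allowed to be either epimer. Lactonisation alone does not produce the 4,5-epoxide; a leaving group at C5 and a separate base step are needed. The same base step must equilibrate C15 without opening the lactone.

17 ⇒ 15. The lactone C3–O bond is cut (anti opening of a 3,4-epoxide by the C16 carboxyl) and C16 is lowered to the alcohol. C3 and C4 then both derive from one epoxide. The forward cyclisation must be 6-exo at C3 with inversion, not 7-endo at C4.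

15 ⇒ 13. The C16–O bond is cut (hydroboration retron of the isopropenyl group). C15 is formed without control, which is acceptable because it is corrected in 19.

13 ⇒ 11. The epoxide C–O bonds and the sulfonate are removed, leaving an E allylic alcohol, the substrate class for which Sharpless epoxidation is most reliable.

11 ⇒ 10 ⇒ 8 + 9. After adjusting the oxidation level, C3=C4 is cut by a Wittig retron. The ylide 9 brings C4, C5 and C18; the olefination must be E-selective.

8 ⇒ 7 ⇒ 5 ⇒ 3. The aldehyde is masked as an acetal, then C11–I and C12–C20 are cut (carbometalation and iodination of a terminal alkyne), and the alkyne is traced to a methyl ketone. This fixes the E geometry of the future C11=C12, which a direct olefination of the methyl ketone would not.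

3 ⇒ 1. C3 and C12 are reconnected as the ring alkene (ozonolysis retron). The chiral pool compound 1 supplies C1 with the correct configuration, and its isopropenyl group supplies C15–C17.

## Other disconnections considered

Alternative 1: The cut goes through C1–C15 and O–C16. The lactone ring is built as a dihydropyran from the oxodienoate A1 and the enol ether A2 by an inverse-demand hetero-Diels–Alder reaction under a chiral bis(oxazoline) complex of divalent copper, giving acetal A3, which must later be oxidised to the lactone.
- In its favour: one catalytic asymmetric step sets C1 and C15, with the methyl trans to the C1 chain through the E geometry of A2 and an endo transition state. On C15 this is better than the chosen plan, which relies on equilibration, and it needs no chiral pool.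
- Against it here: in A3, C3 is an enol-ether sp2 carbon and C4 is an ester carbon. C3 must then be set by a face-selective reduction, and the quaternary C4 with its methyl and C5 must be built by acyclic 1,2-induction. The chosen plan takes both centres from one Sharpless epoxide.
- The acetal-to-lactone oxidation would come late, in a molecule that by then holds epoxides.
- The disconnection does not address the macrocycle, and the chain of A3 ends at a C10 acetate, so an allyl–allyl union at C9–C10 is still required.
- Comparison: the mechanism is pericyclic and reagent-controlled, against stereospecific epoxide chemistry on a chiral-pool core. It is equal to the chosen plan on ring closure, which would probably be the same carbanion–epoxide step, and longer in redox and functional-group steps.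

Alternative 2: The cut is the lactone C3–O bond inside the finished carbocycle. The C16 carboxylate of the macrocyclic bis-epoxy acid A4 opens the 3,4-epoxide at C3 with inversion to give A5, which is the same compound as 30.
- In its favour: the lactone appears only after ring closure, so the macrocyclisation has neither an electrophilic carbonyl nor an acidic C15–H to contend with. On that point it is better than the chosen plan. The inversion at C3 is the same stereospecific event as step 9 of the chosen route, so the two are equal there.
- Against it here: A4 needs a 3,4-epoxide of defined configuration in a ring where C5 is a plain methylene, so there is no allylic hydroxyl for a Sharpless epoxidation.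
- Three trisubstituted alkenes (3,4; 7,8; 11,12) would have to be told apart.
- The transannular opening would have to prefer C3 over the tertiary C4 without the deactivating sulfonate used in the chosen plan, and under acid the 11,12-epoxide is exposed.
- The carbocycle must still be closed by some other method, and C15 must still be set, as in the chosen plan.
- Comparison: this plan removes the main chemoselectivity risk of the chosen key step but moves the risk to selective epoxidation on a macrocycle. Step count would be similar.

Alternative 3: The cut is C1–C2. The 16-membered macrolactone A6 is methylenated with a titanium carbene source (tetravalent titanium) to the allyl vinyl ether A7, whose Claisen rearrangement contracts the ring to the 14-membered ketone A8 with an isopropenyl group on C1.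
- In its favour: macrolactonisation is among the most dependable large-ring closures, which makes it better than a carbanion macrocyclisation on that point. No sulfone has to be installed and removed. The C3 ketone of A8 offers a 1,2-controlled reduction next to the oxygenated C4.
- Against it here: C1 is created in the key step, and the allylic carbon C16 of A7 is a CH2 with no stereocentre to transfer. The configuration at C1 would depend on chair or boat preferences of a macrocyclic transition state steered by remote centres. The chosen plan takes C1 from the chiral pool.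
- The quaternary C4 must be made enantioselectively beforehand.
- Methylenation of a hindered α-silyloxy lactone is demanding.
- After A8 there remain C3 reduction, conversion of the isopropenyl group into the acid (C15 uncontrolled, equal to the chosen plan), lactonisation and the ene step.
- Comparison: ring formation is more secure, but stereocontrol at C1 is less secure, and more steps follow the key step than in the chosen plan.

Key step: step 16

Remark on the chemistry: cembrane numbering is used for all intermediates. The hydroboration in step 8 is assumed to be unselective at C15, and the 15S lactone (C17 trans to the C1 chain, all three ring substituents equatorial) is assumed to be the more stable epimer, which is why C15 is set by equilibration in step 10.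

## Route

Step 1
Reactants: 1 (R)-(+)-limonene
Product: 3 (5R)-7,7-dimethoxy-5-(prop-1-en-2-yl)heptan-2-one, via methoxy hydroperoxide acetal 2 (not isolated)
Conditions: O3, CH2Cl2/MeOH, −78 °C; TsOH·H2O (cat.), 25 °C; NaHCO3, Me2S
Reagents that add atoms: ozone, [O-][O+]=O; methanol, CO
Why: Ozone should attack the electron-rich trisubstituted ring alkene before the 1,1-disubstituted isopropenyl group; in methanol the carbonyl oxide is trapped at the ketone carbon while the free aldehyde is acetalised, and Me2S reduces the hydroperoxide (terminus-differentiating ozonolysis). C1 is not touched.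

Step 2
Reactants: 3
Product: 5 (5R)-7,7-dimethoxy-5-(prop-1-en-2-yl)hept-1-yne, via enol phosphate 4 (not isolated)
Conditions: LiN(iPr)2 (1.05 equiv), THF, −78 °C; ClP(O)(OEt)2, −78 → 25 °C; LiN(iPr)2 (2.3 equiv), −78 → 25 °C; aq. NH4Cl
Reagents that add atoms: none
Why: Kinetic enolisation takes place at the methyl group, the enolate is phosphorylated on oxygen and the enol phosphate is eliminated by further amide (Negishi conversion of a methyl ketone into a terminal alkyne). Acetal and isopropenyl group are inert to amide base.

Step 3
Reactants: 5
Product: 7 (1E,5R)-1-iodo-7,7-dimethoxy-2-methyl-5-(prop-1-en-2-yl)hept-1-ene, via alkenylalane 6 (not isolated)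
Conditions: Me3Al (2.5 equiv), Cp2ZrCl2 (20 mol %), H2O (1 equiv), CH2Cl2, −23 °C; I2, THF, −23 → 0 °C; aq. NaHCO3/Na2S2O3
Reagents that add atoms: trimethylaluminium, C[Al](C)C; iodine, II
Why: Zirconium-catalysed Negishi carboalumination adds methyl and aluminium syn across the terminal alkyne, methyl to the internal carbon, and iodinolysis with retention should give only the E alkenyl iodide, which fixes the later C11=C12 geometry. The water-accelerated low-temperature variant is chosen to spare the acetal.

Step 4
Reactants: 7
Product: 8 (3R,6E)-7-iodo-6-methyl-3-(prop-1-en-2-yl)hept-6-enal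
Conditions: 1 M HCl, THF/H2O, 25 °C
Reagents that add atoms: water, O
Why: Acid hydrolysis of an acyclic dimethyl acetal. C1 is β to the aldehyde and cannot epimerise; alkenyl iodide and isopropenyl group tolerate dilute acid.

Step 5
Reactants: 8; 9 ethyl 2-(triphenylphosphoranylidene)propanoate
Product: 10 ethyl (2E,5R,8E)-9-iodo-2,8-dimethyl-5-(prop-1-en-2-yl)nona-2,8-dienoate
Conditions: CH2Cl2, 25 → 40 °C
Reagents that add atoms: none
Why: Wittig olefination with an α-branched stabilised ylide, which should give the E trisubstituted enoate (C3=C4) under thermodynamic control of the oxaphosphetane.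

Step 6
Reactants: 10
Product: 11 (2E,5R,8E)-9-iodo-2,8-dimethyl-5-(prop-1-en-2-yl)nona-2,8-dien-1-ol
Conditions: iBu2AlH (2.3 equiv), CH2Cl2, −78 °C; aq. potassium sodium tartrate
Reagents that add atoms: none
Why: 1,2-Reduction of the enoate by iBu2AlH at low temperature gives the allylic alcohol; the alkenyl iodide is untouched.

Step 7
Reactants: 11
Product: 13 [(2S,3S)-3-[(2R,5E)-6-iodo-5-methyl-2-(prop-1-en-2-yl)hex-5-en-1-yl]-2-methyloxiran-2-yl]methyl 4-methylbenzenesulfonate, via epoxy alcohol 12 (not isolated)
Conditions: Ti(OiPr)4 (10 mol %), L-(+)-diethyl tartrate (12 mol %), tBuOOH, 4 Å MS, CH2Cl2, −20 °C; P(OMe)3; Et3N, DMAP (cat.), TsCl, −20 → 0 °C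
Reagents that add atoms: tert-butyl hydroperoxide, CC(C)(C)OO; 4-methylbenzenesulfonyl chloride, Cc1ccc(cc1)S(=O)(=O)Cl
Why: Katsuki–Sharpless epoxidation: with the L-(+)-tartrate an E 2-methyl allylic alcohol should give the (2S,3S) epoxy alcohol (3S,4S in cembrane numbering), and only the alkene next to the hydroxyl reacts. Tosylation in the same flask protects the primary alcohol for the oxidation in step 9 and installs the leaving group for step 10.

Step 8
Reactants: 13
Product: 15 [(2S,3S)-3-[(2R,5E)-2-(1-hydroxypropan-2-yl)-6-iodo-5-methylhex-5-en-1-yl]-2-methyloxiran-2-yl]methyl 4-methylbenzenesulfonate (both C15 epimers), via trialkylborane 14 (not isolated)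
Conditions: 9-BBN (1.5 equiv), THF, 0 → 25 °C; NaBO3·4H2O, H2O, 25 °C
Reagents that add atoms: sodium perborate, [Na+].[Na+].O[B-]1(O)OO[B-](O)(O)OO1
Why: Anti-Markovnikov hydroboration with 9-BBN should touch only the unhindered 1,1-disubstituted alkene; the trisubstituted alkenyl iodide, the epoxide and the tosylate are inert, and perborate is a mild oxidant. No facial bias is expected at C15, which is corrected in step 10.

Step 9
Reactants: 15
Product: 17 (2S)-2-hydroxy-2-[(2R,4R)-4-[(3E)-4-iodo-3-methylbut-3-en-1-yl]-5-methyl-6-oxooxan-2-yl]propyl 4-methylbenzenesulfonate (both C15 epimers), via epoxy acid 16 (not isolated)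
Conditions: TEMPO (20 mol %), PhI(OAc)2 (2.5 equiv), MeCN/H2O (1:1), 25 °C; then CSA (10 mol %), CH2Cl2, 25 °C
Reagents that add atoms: water, O
Why: Oxoammonium oxidation in aqueous acetonitrile takes the primary alcohol to the acid, which then opens the epoxide by 6-exo attack at C3 with inversion (acid-catalysed epoxy-acid lactonisation), giving 3R and the cis C1/C3 relation. Attack at C4 would need a seven-membered ring at a carbon deactivated by the CH2OTs group, and the C4–O bond is not broken, so C4 is retained.

Step 10
Reactants: 17
Product: 19 (3S,4R,6R)-4-[(3E)-4-iodo-3-methylbut-3-en-1-yl]-3-methyl-6-[(2S)-2-methyloxiran-2-yl]oxan-2-one, via epimeric epoxy lactones 18 (not isolated)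
Conditions: KN(SiMe3)2 (1.2 equiv), THF, −78 → 0 °C; AcOH
Reagents that add atoms: none
Why: The tertiary alkoxide displaces the primary tosylate (intramolecular Williamson closure, 3-exo-tet) to give the 2,2-disubstituted oxirane with C4 retained. The small excess of the pK-matched, non-nucleophilic amide then enolises the lactone reversibly, so C15 should settle under thermodynamic control on the epimer with all three ring substituents equatorial (15S); the minor epimer is separated and resubmitted.

Step 11
Reactants: 20 but-3-yn-1-ol
Product: 22 (2E)-3-methylpent-2-ene-1,5-diol, via alkenylalane 21 (not isolated)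
Conditions: Me3Al (3 equiv), Cp2ZrCl2 (25 mol %), ClCH2CH2Cl, 25 °C; nBuLi, THF, −78 °C; (CH2O)n, −78 → 25 °C; aq. HCl
Reagents that add atoms: trimethylaluminium, C[Al](C)C; formaldehyde (as paraformaldehyde), C=O
Why: Negishi carboalumination (syn, methyl to the internal carbon) followed by hydroxymethylation of the alkenylalanate with retention should give the E trisubstituted alkene that becomes C7=C8.

Step 12
Reactants: 22
Product: 23 (2E)-1,5-dibromo-3-methylpent-2-ene
Conditions: CBr4 (2.4 equiv), PPh3 (2.4 equiv), CH2Cl2, 0 °C
Reagents that add atoms: tetrabromomethane, BrC(Br)(Br)Br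
Why: Appel bromination of both alcohols under neutral SN2 conditions, which should leave the alkene geometry and position unchanged at 0 °C.

Step 13
Reactants: 23
Product: 24 {[(2E)-5-bromo-3-methylpent-2-en-1-yl]sulfonyl}benzene
Conditions: PhSO2Na (1.0 equiv), DMF, 0 → 25 °C
Reagents that add atoms: sodium benzenesulfinate, [Na+].[O-]S(=O)c1ccccc1
Why: SN2 S-alkylation of the sulfinate. The allylic bromide reacts far faster than the homoallylic primary bromide, so one equivalent should give the mono-sulfone with the E alkene intact.

Step 14
Reactants: 24; 19
Product: 26 (3S,4R,6R)-4-[(3E,7E)-3,7-dimethyl-9-(phenylsulfonyl)nona-3,7-dien-1-yl]-3-methyl-6-[(2S)-2-methyloxiran-2-yl]oxan-2-one, via alkylzinc bromide 25 (not isolated)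
Conditions: Zn dust, LiCl, THF, 50 °C; then 19, Pd(dppf)Cl2 (5 mol %), THF, 25 °C
Reagents that add atoms: none
Why: Zinc insertion assisted by LiCl gives a functionalised alkylzinc that tolerates the sulfone; Negishi sp3–sp2 coupling with the alkenyl iodide proceeds with retention of the E geometry. Alkylzinc halides do not add to lactones or open epoxides, and oxidative addition of zerovalent palladium to the alkenyl iodide is much faster than ionisation of the allylic sulfone.

Step 15
Reactants: 26
Product: 27 (3S,4R,6R)-3-methyl-4-{2-[(2S,3S)-2-methyl-3-[(3E)-3-methyl-5-(phenylsulfonyl)pent-3-en-1-yl]oxiran-2-yl]ethyl}-6-[(2S)-2-methyloxiran-2-yl]oxan-2-one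
Conditions: L-fructose-derived Shi ketone (1.5 equiv), KHSO5 (as Oxone), NaHCO3, aq. Na2EDTA, MeCN, 0 °C, pH about 8
Reagents that add atoms: potassium peroxymonosulfate, [K+].[O-]S(=O)(=O)OO
Why: Shi epoxidation: the chiral dioxirane attacks the only electron-rich alkene (C11=C12), since C7=C8 is deactivated by the allylic sulfone. The spiro transition state of the L-fructose-derived ketone should give the (11S,12S) epoxide by reagent control. The bicarbonate-buffered protocol is chosen so that the lactone is not hydrolysed.

Step 16
Reactants: 27
Product: 29 (1R,3R,4S,7E,11S,12S,15S)-11,12-epoxy-4-hydroxy-6-(phenylsulfonyl)cembr-7-en-16,3-olide (both C6 epimers), via lithiated sulfone 28 (not isolated)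
Conditions: LiN(SiMe3)2 (1.1 equiv), THF (0.002 M), −78 → 25 °C; AcOH
Reagents that add atoms: none
Why: LiN(SiMe3)2 removes the C6 hydrogen, which is allylic and α to the sulfone and some three pK units more acidic than the lactone α-hydrogen, and carbanion 28 attacks the unsubstituted C5 of the 2,2-disubstituted oxirane in an SN2 opening that releases ring strain and leaves the C4 oxygen as a tertiary alkoxide. The closest known reaction type is the intramolecular alkylation of sulfone- or sulfide-stabilised allyl carbanions by epoxides, which has been used to close 14-membered cembranoid rings. The 14-membered carbocycle closes in the endo mode of epoxide opening: the carbanion attacks the oxirane carbon remote from the tether, so both oxirane carbons become ring members and the oxygen stays on the ring as the C4 hydroxyl; the exo alternative (attack at quaternary C4, 13-membered ring) is sterically closed to SN2. No lasting stereocentre is created: the C4–O bond is not broken, so C4 keeps the S configuration from the Sharpless epoxide, and C6 forms as a mixture that step 17 removes. The step needs C5 to be chosen over the 11,12-epoxide; the substrate secures this because C6 and C9 are trans on the E-C7=C8 alkene, so attack at C11 would need a six-membered ring containing an E double bond, and C12 is quaternary. It needs α- and not γ-alkylation of the allyl anion, which charge localisation next to sulfur and the fully substituted C8 provide. It needs the lactone to stay out: the carbonyl is flanked by the C15 branch and would have to close a 12-membered ring, only about one equivalent of a pK-matched amide is used, and since 27 already has the more stable C15 epimer, reversible enolisation cannot erode it. High dilution holds back intermolecular alkylation.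

Step 17
Reactants: 29
Product: 30 (1R,3R,4S,7E,11S,12S,15S)-11,12-epoxy-4-hydroxycembr-7-en-16,3-olide
Conditions: 6% Na(Hg), Na2HPO4, MeOH/THF (3:1), −20 °C
Reagents that add atoms: none
Why: Dissolving-metal reductive desulfonylation: electron transfer cleaves the allylic C–S bond and the allyl anion should be protonated at the less substituted terminus C6, which keeps the trisubstituted E-C7=C8 alkene and removes the C6 stereocentre. The phosphate buffer protects the lactone; the epoxide and the tertiary alcohol are inert.

Step 18
Reactants: 30
Product: 31 (1R,3R,4S,6E,8S,11S,12S,15S)-11,12-epoxy-8-hydroperoxy-4-hydroxycembr-6-en-16,3-olide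
Conditions: O2, visible light, tetraphenylporphyrin (cat.), CH2Cl2, 0 °C
Reagents that add atoms: oxygen, O=O
Why: Schenck ene reaction of singlet oxygen: oxygen bonds to C8 and a hydrogen is taken from C6 on the more substituted side of the alkene (cis effect), which gives the tertiary allylic hydroperoxide with an E-C6=C7 alkene. The C8 configuration is to come from attack on the outer face of the ring alkene. The conditions are neutral and leave the epoxide, lactone and alcohol alone.

## Compound list

1 | (R)-(+)-limonene | CC1=CC[C@@H](CC1)C(C)=C | starting material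
2 | (5R)-2-hydroperoxy-2,7,7-trimethoxy-5-(prop-1-en-2-yl)heptane (C2 epimers) | CC(OC)(OO)CC[C@H](CC(OC)OC)C(C)=C | intermediate (not isolated)
3 | (5R)-7,7-dimethoxy-5-(prop-1-en-2-yl)heptan-2-one | CC(=O)CC[C@H](CC(OC)OC)C(C)=C | intermediate
4 | diethyl (5R)-7,7-dimethoxy-5-(prop-1-en-2-yl)hept-1-en-2-yl phosphate | C=C(OP(=O)(OCC)OCC)CC[C@H](CC(OC)OC)C(C)=C | intermediate (not isolated)
5 | (5R)-7,7-dimethoxy-5-(prop-1-en-2-yl)hept-1-yne | C#CCC[C@H](CC(OC)OC)C(C)=C | intermediate
6 | [(1E,5R)-7,7-dimethoxy-2-methyl-5-(prop-1-en-2-yl)hept-1-en-1-yl]dimethylalane | C[Al](C)/C=C(\C)CC[C@H](CC(OC)OC)C(C)=C | intermediate (not isolated)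
7 | (1E,5R)-1-iodo-7,7-dimethoxy-2-methyl-5-(prop-1-en-2-yl)hept-1-ene | I/C=C(\C)CC[C@H](CC(OC)OC)C(C)=C | intermediate
8 | (3R,6E)-7-iodo-6-methyl-3-(prop-1-en-2-yl)hept-6-enal | I/C=C(\C)CC[C@H](CC=O)C(C)=C | intermediate
9 | ethyl 2-(triphenylphosphoranylidene)propanoate | CCOC(=O)C(C)=P(c1ccccc1)(c1ccccc1)c1ccccc1 | starting material
10 | ethyl (2E,5R,8E)-9-iodo-2,8-dimethyl-5-(prop-1-en-2-yl)nona-2,8-dienoate | I/C=C(\C)CC[C@H](C/C=C(\C)C(=O)OCC)C(C)=C | intermediate
11 | (2E,5R,8E)-9-iodo-2,8-dimethyl-5-(prop-1-en-2-yl)nona-2,8-dien-1-ol | I/C=C(\C)CC[C@H](C/C=C(\C)CO)C(C)=C | intermediate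
12 | [(2S,3S)-3-[(2R,5E)-6-iodo-5-methyl-2-(prop-1-en-2-yl)hex-5-en-1-yl]-2-methyloxiran-2-yl]methanol | I/C=C(\C)CC[C@H](C[C@@H]1O[C@@]1(C)CO)C(C)=C | intermediate (not isolated)
13 | [(2S,3S)-3-[(2R,5E)-6-iodo-5-methyl-2-(prop-1-en-2-yl)hex-5-en-1-yl]-2-methyloxiran-2-yl]methyl 4-methylbenzenesulfonate | I/C=C(\C)CC[C@H](C[C@@H]1O[C@@]1(C)COS(=O)(=O)c1ccc(C)cc1)C(C)=C | intermediate
14 | B-alkyl-9-borabicyclo[3.3.1]nonane from 13 (boron on C16, both C15 epimers) | I/C=C(\C)CC[C@H](C[C@@H]1O[C@@]1(C)COS(=O)(=O)c1ccc(C)cc1)C(C)CB1C2CCCC1CCC2 | intermediate (not isolated)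
15 | [(2S,3S)-3-[(2R,5E)-2-(1-hydroxypropan-2-yl)-6-iodo-5-methylhex-5-en-1-yl]-2-methyloxiran-2-yl]methyl 4-methylbenzenesulfonate (both C15 epimers) | I/C=C(\C)CC[C@H](C[C@@H]1O[C@@]1(C)COS(=O)(=O)c1ccc(C)cc1)C(C)CO | intermediate
16 | (3R,6E)-7-iodo-2,6-dimethyl-3-{[(2S,3S)-3-methyl-3-(tosyloxymethyl)oxiran-2-yl]methyl}hept-6-enoic acid (both C15 epimers) | I/C=C(\C)CC[C@H](C[C@@H]1O[C@@]1(C)COS(=O)(=O)c1ccc(C)cc1)C(C)C(=O)O | intermediate (not isolated)
17 | (2S)-2-hydroxy-2-[(2R,4R)-4-[(3E)-4-iodo-3-methylbut-3-en-1-yl]-5-methyl-6-oxooxan-2-yl]propyl 4-methylbenzenesulfonate (both C15 epimers) | CC1C(=O)O[C@H](C[C@H]1CC/C(C)=C/I)[C@@](C)(O)COS(=O)(=O)c1ccc(C)cc1 | intermediate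
18 | (4R,6R)-4-[(3E)-4-iodo-3-methylbut-3-en-1-yl]-3-methyl-6-[(2S)-2-methyloxiran-2-yl]oxan-2-one (both C15 epimers) | CC1C(=O)O[C@H](C[C@H]1CC/C(C)=C/I)[C@]1(C)CO1 | intermediate (not isolated)
19 | (3S,4R,6R)-4-[(3E)-4-iodo-3-methylbut-3-en-1-yl]-3-methyl-6-[(2S)-2-methyloxiran-2-yl]oxan-2-one | C[C@@H]1C(=O)O[C@H](C[C@H]1CC/C(C)=C/I)[C@]1(C)CO1 | intermediate
20 | but-3-yn-1-ol | C#CCCO | starting material
21 | (E)-alkenyldimethylalane of the aluminium alkoxide of 20 (methyl on C8, aluminium on C7) | C[Al](C)/C=C(\C)CCO[Al](C)C | intermediate (not isolated)
22 | (2E)-3-methylpent-2-ene-1,5-diol | OCC/C(C)=C/CO | intermediate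
23 | (2E)-1,5-dibromo-3-methylpent-2-ene | BrCC/C(C)=C/CBr | intermediate
24 | {[(2E)-5-bromo-3-methylpent-2-en-1-yl]sulfonyl}benzene | BrCC/C(C)=C/CS(=O)(=O)c1ccccc1 | intermediate
25 | [(3E)-3-methyl-5-(phenylsulfonyl)pent-3-en-1-yl]zinc bromide | Br[Zn]CC/C(C)=C/CS(=O)(=O)c1ccccc1 | intermediate (not isolated)
26 | (3S,4R,6R)-4-[(3E,7E)-3,7-dimethyl-9-(phenylsulfonyl)nona-3,7-dien-1-yl]-3-methyl-6-[(2S)-2-methyloxiran-2-yl]oxan-2-one | C[C@@H]1C(=O)O[C@H](C[C@H]1CC/C(C)=C/CC/C(C)=C/CS(=O)(=O)c1ccccc1)[C@]1(C)CO1 | intermediate
27 | (3S,4R,6R)-3-methyl-4-{2-[(2S,3S)-2-methyl-3-[(3E)-3-methyl-5-(phenylsulfonyl)pent-3-en-1-yl]oxiran-2-yl]ethyl}-6-[(2S)-2-methyloxiran-2-yl]oxan-2-one | C[C@@H]1C(=O)O[C@H](C[C@H]1CC[C@]1(C)O[C@H]1CC/C(C)=C/CS(=O)(=O)c1ccccc1)[C@]1(C)CO1 | intermediate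
28 | C6-lithio derivative of 27 | C[C@@H]1C(=O)O[C@H](C[C@H]1CC[C@]1(C)O[C@H]1CC/C(C)=C/C([Li])S(=O)(=O)c1ccccc1)[C@]1(C)CO1 | intermediate (not isolated)
29 | (1R,3R,4S,7E,11S,12S,15S)-11,12-epoxy-4-hydroxy-6-(phenylsulfonyl)cembr-7-en-16,3-olide (both C6 epimers) | C[C@@H]1C(=O)O[C@@H]2C[C@H]1CC[C@]1(C)O[C@H]1CC/C(C)=C/C(S(=O)(=O)c1ccccc1)C[C@]2(C)O | intermediate
30 | (1R,3R,4S,7E,11S,12S,15S)-11,12-epoxy-4-hydroxycembr-7-en-16,3-olide | C[C@@H]1C(=O)O[C@@H]2C[C@H]1CC[C@]1(C)O[C@H]1CC/C(C)=C/CC[C@]2(C)O | intermediate
31 | (1R,3R,4S,6E,8S,11S,12S,15S)-11,12-epoxy-8-hydroperoxy-4-hydroxycembr-6-en-16,3-olide | C[C@@H]1C(=O)O[C@@H]2C[C@H]1CC[C@]1(C)O[C@H]1CC[C@](C)(OO)/C=C/C[C@]2(C)O | target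

## Step count and least certain steps

Total: 18 steps. Longest linear sequence: 15 steps (steps 1–10 and 14–18, from 1); the sulfone fragment 24 takes 3 steps (11–13).

**Step 16 (key step).** The carbanion may add to the lactone carbonyl instead of the oxirane. That acylation would close a 12-membered ring and become irreversible once the ring-opened β-keto sulfone is deprotonated. Opening at the neopentyl-type C5 is slow, so intermolecular alkylation can also compete. The fallback masks the carbonyl. It sets out from 27, which is reduced with iBu2AlH at −78 °C to the lactol F1 and silylated (TBSCl, imidazole) to the silyl lactol ether F2, which has neither an electrophilic carbonyl nor an acidic C15–H. The same amide-base closure would give the macrocyclic silyl lactol ether F3. Bu4NF then frees the macrocyclic lactol F4, and TEMPO/PhI(OAc)2 oxidises it to the lactone, where the sequence returns to the route at 29.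

**Step 18.** Hydrogen abstraction from the C19 methyl (giving the C7 hydroperoxide with an exocyclic alkene) may compete with abstraction from C6, because both lie on the side favoured by the cis effect. Facial selectivity at C8 rests only on the ring conformation. The product can also undergo allylic peroxide shift. The fallback replaces the hydrogen-ene by a metallo-ene reaction and sets out from 29. Zerovalent-palladium catalysis (Pd(PPh3)4, Bu3SnSnBu3), by analogy with allylic acetates, would exchange the sulfonyl group for tin at the less hindered terminus to give the C6 allylstannane F5. Singlet oxygen should then react in an SE2′ stannyl-ene sense, placing oxygen on C8 and the alkene at C6=C7 in the stannyl peroxide F6. Mild hydrolysis on work-up returns to the route at 31. This removes the methyl-abstraction pathway; the face of attack stays substrate-controlled.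

**Step 17.** Protonation of the allyl anion at C8 would move the alkene to C6=C7, and the E geometry could be lost; methoxide could also open the lactone. The fallback changes the bond-forming event from protonation of an allyl anion to hydride capture of a π-allylpalladium complex. It sets out from 29 with Pd(PPh3)4 (cat.) and NaBH4 in THF/iPrOH at 0 °C, where hydride is delivered to the less hindered terminus C6, and returns at 30. No new compound is involved.

**Step 14.** The zinc halide formed in the coupling is a Lewis acid and may open or rearrange the 2,2-disubstituted oxirane; zinc insertion into the bromide may also be slow. The fallback avoids a preformed organozinc: a nickel-catalysed reductive cross-electrophile coupling of 19 with 24 (NiBr2(dme), 4,4′-di-tert-butyl-2,2′-bipyridine, NaI, Mn, dimethylacetamide). It sets out from 19 and 24 and returns at 26 without new compounds.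

**Step 10.** The equilibrium at C15 may not favour the 15S epimer strongly enough, and prolonged contact with base may lead to attack of the lactone enolate on the oxirane. The fallback moves the epimerisation to the aldehyde oxidation level. It sets out from 18, obtained with one equivalent of base and isolated. iBu2AlH at −78 °C gives the lactols F7. Catalytic DBU equilibrates C15 through the open hydroxy aldehyde, and the chair tetrahydropyranol should favour the equatorial methyl in the 15S lactol F8. TEMPO/PhI(OAc)2 then oxidises F8 back to the lactone, returning to the route at 19.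

## Further compounds

F1 | step 16 | lactol (oxan-2-ol, both anomers) of 27 | C[C@@H]1C(O)O[C@H](C[C@H]1CC[C@]1(C)O[C@H]1CC/C(C)=C/CS(=O)(=O)c1ccccc1)[C@]1(C)CO1
F2 | step 16 | tert-butyldimethylsilyl lactol ether of 27 | C[C@@H]1C(O[Si](C)(C)C(C)(C)C)O[C@H](C[C@H]1CC[C@]1(C)O[C@H]1CC/C(C)=C/CS(=O)(=O)c1ccccc1)[C@]1(C)CO1
F3 | step 16 | macrocyclic C16 silyl lactol ether with the C6 phenylsulfonyl group and the C4 hydroxyl | C[C@@H]1C(O[Si](C)(C)C(C)(C)C)O[C@@H]2C[C@H]1CC[C@]1(C)O[C@H]1CC/C(C)=C/C(S(=O)(=O)c1ccccc1)C[C@]2(C)O
F4 | step 16 | macrocyclic C16 lactol corresponding to 29 | C[C@@H]1C(O)O[C@@H]2C[C@H]1CC[C@]1(C)O[C@H]1CC/C(C)=C/C(S(=O)(=O)c1ccccc1)C[C@]2(C)O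
F5 | step 18 | C6 tributylstannyl analogue of 30 (C6 epimers) | C[C@@H]1C(=O)O[C@@H]2C[C@H]1CC[C@]1(C)O[C@H]1CC/C(C)=C/C([Sn](CCCC)(CCCC)CCCC)C[C@]2(C)O
F6 | step 18 | C8 tributylstannylperoxy derivative of 31 | C[C@@H]1C(=O)O[C@@H]2C[C@H]1CC[C@]1(C)O[C@H]1CC[C@](C)(OO[Sn](CCCC)(CCCC)CCCC)/C=C/C[C@]2(C)O
F0 | step 17 | none | none
F0 | step 14 | none | none
F7 | step 10 | lactols from 18 (C15 epimers, both anomers) | CC1C(O)O[C@H](C[C@H]1CC/C(C)=C/I)[C@]1(C)CO1
F8 | step 10 | 15S lactol corresponding to 19 (both anomers) | C[C@@H]1C(O)O[C@H](C[C@H]1CC/C(C)=C/I)[C@]1(C)CO1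
A1 | alternative 1 | methyl (3E,7E)-9-acetoxy-7-methyl-2-oxonona-3,7-dienoate | COC(=O)C(=O)/C=C/CC/C(C)=C/COC(C)=O
A2 | alternative 1 | (E)-1-ethoxypropene | CCO/C=C/C
A3 | alternative 1 | 2-ethoxy-3-methyl dihydropyran-6-carboxylate adduct | C[C@@H]1[C@@H](OCC)OC(C(=O)OC)=C[C@H]1CC/C(C)=C/COC(C)=O
A4 | alternative 2 | macrocyclic (3S,4S):(11S,12S)-bis-epoxy C16 acid | C[C@H](C(=O)O)[C@H]1C[C@@H]2O[C@@]2(C)CC/C=C(C)/CC[C@@H]2O[C@@]2(C)CC1
A5 | alternative 2 | 7,8-ene epoxy lactone (identical with 30) | C[C@@H]1C(=O)O[C@@H]2C[C@H]1CC[C@]1(C)O[C@H]1CC/C(C)=C/CC[C@]2(C)O
A6 | alternative 3 | 16-membered macrolactone (C3 acyl, C16 allylic oxygen, C4 triethylsilyl ether) | O=C1OC/C(C)=C/CC[C@]2(C)O[C@H]2CC/C(C)=C/CC[C@]1(C)O[Si](CC)(CC)CC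
A7 | alternative 3 | 16-membered allyl vinyl ether from A6 | C=C1OC/C(C)=C/CC[C@]2(C)O[C@H]2CC/C(C)=C/CC[C@]1(C)O[Si](CC)(CC)CC
A8 | alternative 3 | 14-membered C3 ketone with C1 isopropenyl | CC(=C)[C@@H]1CC[C@]2(C)O[C@H]2CC/C(C)=C/CC[C@](C)(O[Si](CC)(CC)CC)C(=O)C1
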